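## Retrosynthetic overview

- **Feature:** the only non-aromatic C=C of the 12-membered lactone ring is a Z alkene. It joins the allylic carbinol carbon C3 to the ring B carbon that lies between the diaryl ether oxygen and the CH2OH-bearing carbon. Cutting it by ring-closing metathesis leaves a ring B styrene and a vinyl carbinol ether, both held on one benzoate.
- **Ester cut:** the open diene is cut at the ester C–O bond into a diaryl ether acid and (3S,4S)-3-(methoxymethoxy)non-1-en-4-ol. The alcohol comes from hexanal by asymmetric (Z)-γ-alkoxyallylboration, which sets both stereocentres (syn).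
- **Diaryl ether cut:** the acid is cut at the ring B C–O bond. Methyl 5-hydroxy-2-methylbenzoate attacks 2-bromo-6-fluoro-3-(methoxymethoxy)benzaldehyde by SNAr, then CHO becomes vinyl and Br becomes CH2OH.
- **Ring B pattern:** the contiguous F/CHO/Br/O pattern comes from deprotonating protected 2-bromo-4-fluorophenol between the two halogens. Lithiation of 6-fluoro-2,2-dimethyl-4H-1,3-benzodioxine was rejected, because its ring oxygen cannot guide lithium to the crowded C5 and C7 would compete.
- **Ring order:** rings A and B are bought. The temporary 1,3-benzodioxine ring is closed in step 8, the 12-membered ring in step 12, and the benzodioxine is opened again in step 13.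

Key step: step 12

Remark: both sp3 carbons of the macrocycle are S. With O > neighbouring carbinol carbon > chain at each centre, this is the syn (threo) diol pattern.

Assumption: the allylborane made from (+)-Ipc2BOMe (from (−)-α-pinene) attacks the Re face of hexanal. This mirrors the Si-face attack known for the (−)-Ipc2BOMe series on unbranched aliphatic aldehydes.

## Route

**Step 1**
Reactants: 1 5-hydroxy-2-methylbenzoic acid
Product: 2 methyl 5-hydroxy-2-methylbenzoate
Conditions: MeOH, H2SO4 (cat.), reflux
Reagents that add atoms: methanol, CO
Why: Fischer esterification under acid catalysis leaves the phenol free as the later SNAr nucleophile and masks the acid through the basic steps.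

**Step 2**
Reactants: 3 2-bromo-4-fluorophenol
Product: 4 2-bromo-4-fluoro-1-(methoxymethoxy)benzene
Conditions: MOMCl, iPr2NEt, CH2Cl2, 0 °C → rt
Reagents that add atoms: chloromethyl methyl ether (MOMCl), COCCl
Why: Base-mediated O-alkylation of the phenol (acetal protection) gives an ether that tolerates amide base, carbonate and ylide and, unlike a silyl ether, also the fluoride released later in the SNAr step.

**Step 3**
Reactants: 4 2-bromo-4-fluoro-1-(methoxymethoxy)benzene
Product: 6 2-bromo-6-fluoro-3-(methoxymethoxy)benzaldehyde, via aryllithium 5 (not isolated)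
Conditions: LiN(iPr)2, THF, −78 °C; DMF, −78 °C; AcOH, then H2O
Reagents that add atoms: N,N-dimethylformamide, CN(C)C=O
Why: Directed ortho-metalation under acidity control removes the one ring proton flanked by both Br and F, giving the most stabilised aryllithium (no drive for halogen dance, persistent at −78 °C), and DMF formylates it to fix the contiguous F/CHO/Br/O pattern of ring B.

**Step 4**
Reactants: 6 2-bromo-6-fluoro-3-(methoxymethoxy)benzaldehyde; 2 methyl 5-hydroxy-2-methylbenzoate
Product: 7 methyl 5-[3-bromo-2-formyl-4-(methoxymethoxy)phenoxy]-2-methylbenzoate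
Conditions: K2CO3, DMF, 90 °C
Reagents that add atoms: none
Why: Nucleophilic aromatic substitution by addition–elimination, in which the phenoxide of 2 attacks the C–F carbon ortho to the formyl group and fluoride leaves far more readily than the other ortho halogen, so the diaryl ether forms with the C–Br bond intact.

**Step 5**
Reactants: 7 methyl 5-[3-bromo-2-formyl-4-(methoxymethoxy)phenoxy]-2-methylbenzoate
Product: 8 methyl 5-[3-bromo-2-ethenyl-4-(methoxymethoxy)phenoxy]-2-methylbenzoate
Conditions: Ph3PCH3Br, KOtBu, THF, 0 °C → rt
Reagents that add atoms: methyltriphenylphosphonium bromide, C[P+](c1ccccc1)(c1ccccc1)c1ccccc1.[Br-]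
Why: Wittig methylenation with the non-stabilised ylide converts the hindered aldehyde into the styrene much faster than the ylide can touch the aryl ester.

**Step 6**
Reactants: 8 methyl 5-[3-bromo-2-ethenyl-4-(methoxymethoxy)phenoxy]-2-methylbenzoate
Product: 9 methyl 5-(3-bromo-2-ethenyl-4-hydroxyphenoxy)-2-methylbenzoate
Conditions: HCl (1.25 M in MeOH), 40 °C
Reagents that add atoms: none
Why: Acid-catalysed transacetalisation to methanol cleaves the aryl MOM ether easily because phenol is a good leaving group, and doing it before the benzylic alcohol exists prevents formation of a cyclic formaldehyde acetal or a benzylic methyl ether.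

**Step 7**
Reactants: 9 methyl 5-(3-bromo-2-ethenyl-4-hydroxyphenoxy)-2-methylbenzoate
Product: 11 methyl 5-[2-ethenyl-4-hydroxy-3-(hydroxymethyl)phenoxy]-2-methylbenzoate, via benzylic acetate 10 (not isolated)
Conditions: AcOCH2BF3K, Pd(dba)2 (5 mol %), RuPhos (10 mol %), Na2CO3, dioxane/H2O 10:1, 100 °C
Reagents that add atoms: potassium (acetoxymethyl)trifluoroborate, CC(=O)OC[B-](F)(F)F.[K+]
Why: Suzuki–Miyaura coupling of an sp3 organotrifluoroborate (palladium-catalysed hydroxymethylation of aryl halides), in which zerovalent palladium on the bulky electron-rich biaryl phosphine inserts into the hindered C–Br bond, the acetoxymethyl group is transferred, and aqueous carbonate hydrolyses the primary acetate in the same pot while the hindered methyl benzoate survives.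

**Step 8**
Reactants: 11 methyl 5-[2-ethenyl-4-hydroxy-3-(hydroxymethyl)phenoxy]-2-methylbenzoate
Product: 12 methyl 5-[(5-ethenyl-2,2-dimethyl-4H-1,3-benzodioxin-6-yl)oxy]-2-methylbenzoate
Conditions: Me2C(OMe)2, PPTS (cat.), CH2Cl2, rt
Reagents that add atoms: 2,2-dimethoxypropane, COC(C)(C)OC
Why: Acid-catalysed ketal exchange closes the six-membered 1,3-benzodioxine on the salicyl alcohol unit, which protects both hydroxyl groups at once and ties the ortho CH2O substituent back from the vinyl group.

**Step 9**
Reactants: 12 methyl 5-[(5-ethenyl-2,2-dimethyl-4H-1,3-benzodioxin-6-yl)oxy]-2-methylbenzoate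
Product: 13 5-[(5-ethenyl-2,2-dimethyl-4H-1,3-benzodioxin-6-yl)oxy]-2-methylbenzoic acid
Conditions: LiOH, THF/MeOH/H2O, 50 °C; then 0.5 M HCl to pH 4, 0 °C
Reagents that add atoms: lithium hydroxide, [Li+].[OH-]
Why: Saponification (acyl–oxygen cleavage by hydroxide) removes the methyl ester while ketal, diaryl ether and styrene are inert to base, and the brief cold acidification spares the ketal.

**Step 10**
Reactants: 14 3-(methoxymethoxy)prop-1-ene; 15 hexanal
Product: 19 (3S,4S)-3-(methoxymethoxy)non-1-en-4-ol, via (Z)-allyllithium 16 (not isolated), via (Z)-alkoxyallylborane 17 (not isolated), via borinate 18 (not isolated)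
Conditions: s-BuLi, THF, −78 °C; (+)-Ipc2BOMe, −78 °C; BF3·OEt2, then 15, −78 °C → rt; NaOH, H2O2, H2O
Reagents that add atoms: none
Why: Brown asymmetric alkoxyallylboration, in which kinetic lithiation gives the chelated Z-allyllithium, boron transfer and methoxide removal by BF3 give the (Z)-γ-alkoxyallylborane, and its closed chair (Zimmerman–Traxler) transition state turns the Z geometry into the syn relationship while the isopinocampheyl groups direct attack to the Re face of hexanal, setting C4 as S and C3 as S.

**Step 11**
Reactants: 13 5-[(5-ethenyl-2,2-dimethyl-4H-1,3-benzodioxin-6-yl)oxy]-2-methylbenzoic acid; 19 (3S,4S)-3-(methoxymethoxy)non-1-en-4-ol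
Product: 21 (3S,4S)-3-(methoxymethoxy)non-1-en-4-yl 5-[(5-ethenyl-2,2-dimethyl-4H-1,3-benzodioxin-6-yl)oxy]-2-methylbenzoate, via mixed anhydride 20 (not isolated)
Conditions: 2,4,6-Cl3C6H2COCl, Et3N, toluene, rt; then 19, DMAP, toluene, rt → 40 °C
Reagents that add atoms: none
Why: Yamaguchi esterification through the mixed anhydride under DMAP catalysis acylates the hindered secondary alcohol at oxygen, so C4 keeps its configuration and both acetal groups are untouched.

**Step 12**
Reactants: 21 (3S,4S)-3-(methoxymethoxy)non-1-en-4-yl 5-[(5-ethenyl-2,2-dimethyl-4H-1,3-benzodioxin-6-yl)oxy]-2-methylbenzoate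
Product: 22 Z-configured 12-membered macrolactone, the MOM ether (allylic oxygen) and acetonide (phenol and benzylic oxygens of ring B) of the target, S at both ring sp3 carbons
Conditions: Ru(κ2-NO3)(=CH-C6H4-2-OiPr)[κ2-C,C-1-(adamantane-1,2-diyl)-3-(2,6-iPr2C6H3)imidazolidin-2-ylidene] (2 × 5 mol %), ClCH2CH2Cl (2 mM), 60 °C, static vacuum
Reagents that add atoms: none
Why: This is a Chauvin-type ring-closing olefin metathesis, and the closest known reactions are the Z-selective macrocyclic closure of terminal dienes and the Z-selective cross metathesis of allylically branched terminal alkenes with this family of cyclometalated nitrato ruthenium carbenes, together with the closure of diaryl-ether-bridged styrene/vinyl carbinol esters by ordinary ruthenium carbenes. After loss of the isopropoxystyrene ligand the catalyst should load on the vinyl group next to C3, since the ring B styrene carries two ortho substituents (aryloxy oxygen and benzodioxine CH2) and is a poor site of initiation. The alkylidene then adds intramolecularly across the styrene to a side-bound ruthenacyclobutane whose cycloreversion releases the 12-membered ring, closed end to end between the two internal CH carbons of the diene, and a ruthenium methylidene that carries the chain while ethylene is removed under vacuum. No stereocentre is created, C3 and C4 are spectators under these neutral conditions, and the new stereo-element is the alkene geometry. Z over E is needed and must come from the catalyst, because a ring of this size can hold either geometry: in the side-bound metallacycle the N-aryl group lies over the ring and pushes the aryl and carbinol substituents to the same, opposite face, which gives the cis alkene under kinetic control. The substrate helps through the unequal hindrance of its two alkenes (ordered initiation, slow homodimerisation), the diaryl ether hinge, the tied-back ketal and the small MOM group (ends close, ortho bulk minimal), high dilution (ring over oligomer), and a product alkene so shielded that it should not be reopened and equilibrated.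

**Step 13**
Reactants: 22 Z-configured protected macrolactone
Product: 23 CNP0191798.1, the target
Conditions: Me2BBr, CH2Cl2, −78 °C; then THF/sat. aq. NaHCO3, 0 °C
Reagents that add atoms: none
Why: Lewis-acid cleavage of acetals with bromodimethylborane at −78 °C attacks the MOM ether and the ketal at their acetal carbons only, and the bicarbonate work-up frees the three hydroxyl groups, while ester, aryl ether, allylic C–O bond and Z alkene are not attacked, so both stereocentres and the alkene geometry pass unchanged into the target.

## Compound list

1 | 5-hydroxy-2-methylbenzoic acid | Cc1ccc(O)cc1C(=O)O | starting material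
2 | methyl 5-hydroxy-2-methylbenzoate | COC(=O)c1cc(O)ccc1C | intermediate
3 | 2-bromo-4-fluorophenol | Oc1ccc(F)cc1Br | starting material
4 | 2-bromo-4-fluoro-1-(methoxymethoxy)benzene | COCOc1ccc(F)cc1Br | intermediate
5 | [2-bromo-6-fluoro-3-(methoxymethoxy)phenyl]lithium (formed in the flask) | [Li]c1c(F)ccc(OCOC)c1Br | intermediate
6 | 2-bromo-6-fluoro-3-(methoxymethoxy)benzaldehyde | O=Cc1c(F)ccc(OCOC)c1Br | intermediate
7 | methyl 5-[3-bromo-2-formyl-4-(methoxymethoxy)phenoxy]-2-methylbenzoate | COC(=O)c1cc(ccc1C)Oc1ccc(OCOC)c(Br)c1C=O | intermediate
8 | methyl 5-[3-bromo-2-ethenyl-4-(methoxymethoxy)phenoxy]-2-methylbenzoate | COC(=O)c1cc(ccc1C)Oc1ccc(OCOC)c(Br)c1C=C | intermediate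
9 | methyl 5-(3-bromo-2-ethenyl-4-hydroxyphenoxy)-2-methylbenzoate | COC(=O)c1cc(ccc1C)Oc1ccc(O)c(Br)c1C=C | intermediate
10 | methyl 5-[3-(acetoxymethyl)-2-ethenyl-4-hydroxyphenoxy]-2-methylbenzoate (formed in the flask) | COC(=O)c1cc(ccc1C)Oc1ccc(O)c(COC(C)=O)c1C=C | intermediate
11 | methyl 5-[2-ethenyl-4-hydroxy-3-(hydroxymethyl)phenoxy]-2-methylbenzoate | COC(=O)c1cc(ccc1C)Oc1ccc(O)c(CO)c1C=C | intermediate
12 | methyl 5-[(5-ethenyl-2,2-dimethyl-4H-1,3-benzodioxin-6-yl)oxy]-2-methylbenzoate | COC(=O)c1cc(ccc1C)Oc1ccc2OC(C)(C)OCc2c1C=C | intermediate
13 | 5-[(5-ethenyl-2,2-dimethyl-4H-1,3-benzodioxin-6-yl)oxy]-2-methylbenzoic acid | Cc1ccc(cc1C(=O)O)Oc1ccc2OC(C)(C)OCc2c1C=C | intermediate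
14 | 3-(methoxymethoxy)prop-1-ene (allyl methoxymethyl ether) | C=CCOCOC | starting material
15 | hexanal | CCCCCC=O | starting material
16 | (Z)-3-(methoxymethoxy)allyllithium (formed in the flask) | [Li]C/C=C\OCOC | intermediate
17 | [(Z)-3-(methoxymethoxy)allyl]diisopinocampheylborane, Ipc groups from (−)-α-pinene (formed in the flask) | COCO/C=C\CB([C@H]1C[C@H]2C[C@@H]([C@@H]1C)C2(C)C)[C@H]1C[C@H]2C[C@@H]([C@@H]1C)C2(C)C | intermediate
18 | (3S,4S)-3-(methoxymethoxy)non-1-en-4-yl diisopinocampheylborinate (formed in the flask) | CCCCC[C@H](OB([C@H]1C[C@H]2C[C@@H]([C@@H]1C)C2(C)C)[C@H]1C[C@H]2C[C@@H]([C@@H]1C)C2(C)C)[C@@H](OCOC)C=C | intermediate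
19 | (3S,4S)-3-(methoxymethoxy)non-1-en-4-ol | CCCCC[C@H](O)[C@@H](OCOC)C=C | intermediate
20 | mixed anhydride of 13 and 2,4,6-trichlorobenzoic acid (formed in the flask) | Cc1ccc(cc1C(=O)OC(=O)c1c(Cl)cc(Cl)cc1Cl)Oc1ccc2OC(C)(C)OCc2c1C=C | intermediate
21 | (3S,4S)-3-(methoxymethoxy)non-1-en-4-yl 5-[(5-ethenyl-2,2-dimethyl-4H-1,3-benzodioxin-6-yl)oxy]-2-methylbenzoate | CCCCC[C@H](OC(=O)c1cc(ccc1C)Oc1ccc2OC(C)(C)OCc2c1C=C)[C@@H](OCOC)C=C | intermediate
22 | Z-configured 12-membered macrolactone, MOM ether and acetonide of the target | CCCCC[C@@H]1OC(=O)c2cc(ccc2C)Oc2ccc3OC(C)(C)OCc3c2/C=C\[C@@H]1OCOC | intermediate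
23 | CNP0191798.1: 12-membered lactone with meta-bridged methyl-bearing ring A, ortho-bridged ring B carrying OH and CH2OH, Z-styrenyl alkene, (S)-allylic carbinol and (S)-pentyl-bearing ester carbon | CCCCC[C@@H]1OC(=O)c2cc(ccc2C)Oc2ccc(O)c(CO)c2/C=C\[C@@H]1O | target

## Step count and risks

Total step count: 13.
Longest linear sequence: 11 steps, from 3 to 23 (steps 2–9 and 11–13).

**Step 12 (ring closure).** The alkylidene loaded at the allylic ether end may not reach the doubly ortho-substituted styrene before the cyclometalated catalyst decays, so conversion stalls. The geometry may also erode through ethenolysis and re-closure if ethylene is not removed.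

The fallback separates ring closure from control of geometry. It sets out from 21 and comes back at 22.
- Diene 21 is closed with the more reactive, non-selective second-generation Hoveyda–Grubbs catalyst RuCl2(H2IMes)(=CH-C6H4-2-OiPr) in hot dilute toluene. This closure is well known for diaryl-ether-bridged styrene/vinyl carbinol esters and is expected to favour the E-configured macrolactone F1.
- This material, alone or mixed with 22, is irradiated at 450 nm with fac-Ir(ppy)3 in MeCN. Triplet energy transfer to the styrene chromophore pumps the more planar E isomer into the more twisted, poorer-accepting Z isomer 22.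
- 22 is separated, and recovered E isomer is recycled.

**Step 13 (global deprotection).** The Z-cinnamyl-type C–O bond may ionise. The neighbouring benzylic alcohol could then capture the allyl cation, or the salicyl alcohol could lose water toward a quinone methide, and these processes could compete with acetal cleavage.

The fallback exchanges the acetal groups for fluoride-labile groups before the alkene is conjugated. It sets out from 21 and comes back at 23.
- Aqueous HCl in THF at 40 °C acts on 21, whose isolated vinyl carbinol ether is much harder to ionise, to give the diene triol F2.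
- TBSOTf and 2,6-lutidine give its tris(tert-butyldimethylsilyl) ether F3.
- Ring closure under the conditions of step 12 gives the silylated Z-macrolactone F4.
- HF·pyridine in THF/pyridine frees 23 without any acid-labile acetal left to cleave.

**Step 7 (hydroxymethylation).** Oxidative addition at the electron-rich, doubly ortho-substituted C–Br bond may be slow, so that protodebromination of the arene or protodeboronation of the reagent outruns the coupling.

The fallback brings in the carbon as carbon monoxide instead of an sp3 boron reagent. It sets out from 8 and comes back at 11.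
- Reductive carbonylation of 8 with Pd(OAc)2, di(1-adamantyl)-n-butylphosphine, TMEDA and CO/H2 in toluene at 100 °C gives the MOM-protected aryl aldehyde F5.
- HCl in MeOH removes the MOM group at the aldehyde stage, where no benzylic alcohol is present, to give the salicylaldehyde F6.
- NaBH4 in MeOH at 0 °C reduces the aldehyde, but not the benzoate, to give 11.

## Further compounds

F1 | step 12 | E-configured 12-membered macrolactone, geometric isomer of 22 | CCCCC[C@@H]1OC(=O)c2cc(ccc2C)Oc2ccc3OC(C)(C)OCc3c2/C=C/[C@@H]1OCOC
F2 | step 13 | (3S,4S)-3-hydroxynon-1-en-4-yl 5-[2-ethenyl-4-hydroxy-3-(hydroxymethyl)phenoxy]-2-methylbenzoate | CCCCC[C@H](OC(=O)c1cc(ccc1C)Oc1ccc(O)c(CO)c1C=C)[C@@H](O)C=C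
F3 | step 13 | tris(tert-butyldimethylsilyl) ether of F2 | CCCCC[C@H](OC(=O)c1cc(ccc1C)Oc1ccc(O[Si](C)(C)C(C)(C)C)c(CO[Si](C)(C)C(C)(C)C)c1C=C)[C@@H](O[Si](C)(C)C(C)(C)C)C=C
F4 | step 13 | tris(tert-butyldimethylsilyl) ether of the target, Z-macrolactone | CCCCC[C@@H]1OC(=O)c2cc(ccc2C)Oc2ccc(O[Si](C)(C)C(C)(C)C)c(CO[Si](C)(C)C(C)(C)C)c2/C=C\[C@@H]1O[Si](C)(C)C(C)(C)C
F5 | step 7 | methyl 5-[2-ethenyl-3-formyl-4-(methoxymethoxy)phenoxy]-2-methylbenzoate | COC(=O)c1cc(ccc1C)Oc1ccc(OCOC)c(C=O)c1C=C
F6 | step 7 | methyl 5-(2-ethenyl-3-formyl-4-hydroxyphenoxy)-2-methylbenzoate | COC(=O)c1cc(ccc1C)Oc1ccc(O)c(C=O)c1C=C
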